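**Strategy.** Each ring of the target is a catechol whose C5 hydroxyl sits ortho to the C4 hydroxyl (C1 = bridge carbon, C2/C3 = Br). The two C5–O bonds are therefore disconnected to C5 formyl groups. A two-fold Dakin oxidation of the methylene-bridged bis-salicylaldehyde 7 should turn both CHO groups into OH in one operation and give the target directly, without protecting groups. Precursor 7 is 5,5'-methylenebis(3,4-dibromo-2-hydroxybenzaldehyde). It is assembled from 2,3-dibromophenol by magnesium-mediated ortho-formylation and acid-catalysed bridging with trioxane para to the hydroxyl, so the purchased phenol leaves no regiochemical choice open.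

Key step: step 3

Remark: the target has no stereocentre (identical rings, CH2 bridge), so it is achiral and needs no enantiocontrol; positions are given in target numbering (C1 bridge, C2/C3 Br, C4/C5 OH, C6 H) unless a compound name implies its own numbering.

**Step 1**
Reactants: 1 2,3-dibromophenol; 2 paraformaldehyde
Product: 4 3,4-dibromo-2-hydroxybenzaldehyde, via 2,3-dibromo-6-(hydroxymethyl)phenol 3 (not isolated)
Conditions: MgCl2 (anhydrous, 2 equiv), Et3N (2 equiv), (CH2O)n (3 equiv), THF, reflux; then 1 M HCl
Reagents that add atoms: paraformaldehyde (as formaldehyde), C=O
Why: Magnesium-mediated ortho-formylation (Casnati–Skattebøl reaction): the aryloxymagnesium species should deliver coordinated formaldehyde through a six-membered transition state to the only unsubstituted ortho carbon, and the magnesium alkoxide of 3 is then oxidised by a second formaldehyde in an Oppenauer-type hydride transfer, a sequence well established for 2-bromophenol that leaves the free para position untouched.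

**Step 2**
Reactants: 4 3,4-dibromo-2-hydroxybenzaldehyde (two molecules); 5 1,3,5-trioxane
Product: 7 5,5'-methylenebis(3,4-dibromo-2-hydroxybenzaldehyde), via 5-hydroxymethyl aldehyde 6 (not isolated)
Conditions: 1,3,5-trioxane (0.17 equiv), conc. H2SO4/AcOH (1:4 v/v), 90 °C, N2
Reagents that add atoms: 1,3,5-trioxane, C1OCOCO1
Why: Acid-catalysed hydroxymethylation followed by Friedel–Crafts benzylation, the methylene bridging known for salicylaldehyde and for polyhalophenols, should occur only at C5 of 4 (para to the hydroxyl, meta to the formyl group), because the C3 bromine blocks the other activated site and so prevents chain growth, and the moderate acidity of H2SO4/AcOH leaves the hydrogen-bonded aldehyde largely unprotonated.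

**Step 3**
Reactants: 7 5,5'-methylenebis(3,4-dibromo-2-hydroxybenzaldehyde); 8 hydrogen peroxide
Product: 10 bis(2,3-dibromo-4,5-dihydroxyphenyl)methane, via bis-formate 9 (not isolated)
Conditions: 30% aq. H2O2 (2.4 equiv), NaOH (2.2 equiv), degassed H2O/THF, N2, 0 °C to rt; then Na2SO3, 1 M HCl
Reagents that add atoms: hydrogen peroxide, OO
Why: Each formyl carbon of the dianion of 7 takes up HOO−, and the resulting peroxy-hemiacetal collapses by a 1,2-shift of the aryl carbon (C1 of each salicylaldehyde ring, C5 in target numbering) onto the proximal peroxide oxygen as the O–O bond breaks, creating both new aryl C–O bonds in bis-formate 9, which hydroxide cleaves in the same pot. The closest known reaction type is the Dakin oxidation of halogenated salicylaldehydes to halocatechols, a Baeyer–Villiger-type migration. No ring is closed and no stereocentre is created, so neither a closure mode nor a stereocontrol element applies. The step needs aryl migration to win over hydride migration (which would give the salicylic acids); the ortho phenoxide at target C4 secures this by donating into the migrating ring despite the two bromines. The step also needs the catechol to survive, which one equivalent of base and little more than one of peroxide per aldehyde should ensure, since the medium drifts towards neutral as formic acid is released, with air excluded and residual peroxide destroyed by sulfite before acidification.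

**Compound list**
1 | 2,3-dibromophenol | Oc1cccc(Br)c1Br | starting material
2 | paraformaldehyde (solid polymer; SMILES of the monomer unit) | C=O | starting material
3 | 2,3-dibromo-6-(hydroxymethyl)phenol (present as its magnesium alkoxide) | OCc1ccc(Br)c(Br)c1O | intermediate
4 | 3,4-dibromo-2-hydroxybenzaldehyde | O=Cc1ccc(Br)c(Br)c1O | intermediate
5 | 1,3,5-trioxane | C1OCOCO1 | starting material
6 | 3,4-dibromo-2-hydroxy-5-(hydroxymethyl)benzaldehyde | O=Cc1cc(CO)c(Br)c(Br)c1O | intermediate
7 | 5,5'-methylenebis(3,4-dibromo-2-hydroxybenzaldehyde) | O=Cc1cc(Cc2cc(C=O)c(O)c(Br)c2Br)c(Br)c(Br)c1O | intermediate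
8 | hydrogen peroxide | OO | starting material
9 | bis(2,3-dibromo-5-formyloxy-4-hydroxyphenyl)methane | O=COc1cc(Cc2cc(OC=O)c(O)c(Br)c2Br)c(Br)c(Br)c1O | intermediate
10 | bis(2,3-dibromo-4,5-dihydroxyphenyl)methane | Oc1cc(Cc2cc(O)c(O)c(Br)c2Br)c(Br)c(Br)c1O | target

**Total step count:** 3. **Longest linear sequence:** 3.

**Steps most likely to fail, riskiest first**

(a) Step 2, the methylene bridging. Substitution at C5 of the doubly brominated, formyl-bearing ring may be slow, so the condensation could stall at the benzylic alcohol stage. At the temperature needed, ring sulfonation or acid-promoted loss or migration of the bromine ortho to the hydroxyl could take over. The fallback sets out from 4 and forms the two C–C bonds separately. Blanc chloromethylation of 4 (paraformaldehyde, conc. HCl, ZnCl2, 60 °C) should give 3,4-dibromo-5-(chloromethyl)-2-hydroxybenzaldehyde F1, which has no activated free position and so cannot self-condense. F1 then benzylates a second equivalent of 4 at C5 in a Friedel–Crafts reaction (catalytic TfOH, hexafluoroisopropanol/1,2-dichloroethane, 60 °C), which returns to 7.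

(b) Step 3, the double Dakin oxidation. The freed catechol rings may be oxidised further to ortho-quinones and ring-opened acids in basic peroxide, or hydride shift may compete and give carboxylic acids. The fallback sets out from 7 and introduces the oxygen while its neighbour is masked.
- O-methylation (MeI, K2CO3, DMF) should give 5,5'-methylenebis(3,4-dibromo-2-methoxybenzaldehyde) F2.
- Baeyer–Villiger oxidation with mCPBA in CH2Cl2 should give bis(2,3-dibromo-5-formyloxy-4-methoxyphenyl)methane F3.
- Aqueous NaOH/MeOH followed by HCl should cleave the formates to bis(2,3-dibromo-5-hydroxy-4-methoxyphenyl)methane F4.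
- BBr3 in CH2Cl2 (−78 °C to rt) removes both methyl groups and returns to the route at 10, so no free catechol ever meets an oxidant.

(c) Step 1, the ortho-formylation. C–C bond formation at the electron-poor dibromophenoxide may be slow, which would allow methoxymethylation by excess formaldehyde or incomplete conversion. The fallback sets out from 1 and separates hydroxymethylation from oxidation. Phenylboronic acid-templated ortho-hydroxymethylation (PhB(OH)2, paraformaldehyde, cat. propionic acid, toluene, Dean–Stark) should give 7,8-dibromo-2-phenyl-4H-1,3,2-benzodioxaborin F5. Exchange with propane-1,3-diol releases 2,3-dibromo-6-(hydroxymethyl)phenol 3, isolated this time, and activated MnO2 (EtOAc, rt) oxidises the benzylic alcohol to 4, where the route is rejoined.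

**Further compounds**
F1 | step 2 | 3,4-dibromo-5-(chloromethyl)-2-hydroxybenzaldehyde | O=Cc1cc(CCl)c(Br)c(Br)c1O
F2 | step 3 | 5,5'-methylenebis(3,4-dibromo-2-methoxybenzaldehyde) | COc1c(C=O)cc(Cc2cc(C=O)c(OC)c(Br)c2Br)c(Br)c1Br
F3 | step 3 | bis(2,3-dibromo-5-formyloxy-4-methoxyphenyl)methane | COc1c(OC=O)cc(Cc2cc(OC=O)c(OC)c(Br)c2Br)c(Br)c1Br
F4 | step 3 | bis(2,3-dibromo-5-hydroxy-4-methoxyphenyl)methane | COc1c(O)cc(Cc2cc(O)c(OC)c(Br)c2Br)c(Br)c1Br
F5 | step 1 | 7,8-dibromo-2-phenyl-4H-1,3,2-benzodioxaborin | Brc1ccc2COB(c3ccccc3)Oc2c1Br
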